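**Direct plan and its weak points**

A direct plan would close ring B last. The dilithio derivative of 1-(2-bromo-3-methoxyphenyl)cyclopropan-1-ol A1 would be added to 4-[(tert-butyldimethylsilyl)oxy]-5-methoxy-1-naphthaldehyde A2. Desilylation would give the naphthol diol A3, a chiral phosphoric acid would close ring B to the 4-aryltetralone A4 through a quinone methide/cyclopropanol ring opening, and the ketone would be reduced by asymmetric transfer hydrogenation.
- Closure of ring B (C3–C4 bond): it would be an enantioselective C–C attack of a cyclopropanol on a quinone methide with no precedent. It would have to beat O-closure and protonolysis on the intermediate A3, which would be too labile to store, and it alone would carry the C4 stereocentre.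
- Late reduction of the C1 ketone: C1 would be set separately from C4, by catalyst control against an unknown bias of the C4 aryl group. The cis relation would be hoped for, not enforced.
- The run-up: five steps on the naphthalene branch (bromination, silylation, formylation, addition, desilylation) would be spent before any stereocentre exists, two of them only putting on and taking off a silyl group.

**Retrosynthetic overview**

Ring labels: ring A is the methoxy-bearing benzene ring of the tetralin (C4a, C5–C8, C8a), ring B its saturated ring (C1–C4), ring C the phenol ring of the naphthalene (C1′–C4′) and ring D its methoxy ring (C5′–C8′).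
- Feature used: in ring B the C1 oxygen and the C4–C1′ bond are cis-1,4, and C4 is the only benzylic carbon whose cation the ortho C5 methoxy of ring A stabilises. The target is cut at C4–C1′: the C1 oxygen is first tied to C4 as a 1,4-oxygen bridge, then used as the anchor from which a boron-bound naphthyl group is handed to C4 on the face the oxygen leaves.
- Ring order: rings A/B come intact from 5-methoxy-1-tetralone and rings C/D from 8-methoxy-1-naphthol. No carbocycle is closed; the only ring events are closing (step 2) and opening (step 6) of the oxygen bridge.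
- Weak steps avoided: C1 is set first by a ketone reduction on the simplest substrate, and C4 follows from C1 by the geometry of the bridge, so no catalyst/substrate matching, quinone methide or cyclopropanol is needed. The one protecting group (an acetate) leaves in the work-up of the key step.

Key step: step 6

Assumption: the target SMILES is read as the cis-(1S,4S) isomer (C1–OH and C4–aryl on the same face of ring B); 5-methoxy-1-tetralone and 8-methoxy-1-naphthol are taken as purchasable.

**Route**

Step 1
Reactants: 1 5-methoxy-3,4-dihydronaphthalen-1(2H)-one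
Product: 2 (S)-5-methoxy-1,2,3,4-tetrahydronaphthalen-1-ol
Conditions: RuCl(p-cymene)[(S,S)-TsDPEN] (0.5 mol %), HCO2H/Et3N (5:2), EtOAc, 35 °C
Reagents that add atoms: none
Why: Noyori asymmetric transfer hydrogenation of an aryl alkyl ketone, for which 1-tetralones are model substrates; the (S,S)-catalyst should give the (S)-carbinol, and C1 is the only stereocentre of the route set by a reagent.

Step 2
Reactants: 2 (S)-5-methoxy-1,2,3,4-tetrahydronaphthalen-1-ol
Product: 3 (1S,4R)-5-methoxy-1,2,3,4-tetrahydro-1,4-epoxynaphthalene
Conditions: DDQ (1.2 equiv), 2,6-dichloropyridine (2 equiv), 4 Å MS, ClCH2CH2Cl (0.02 M), 0 °C → rt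
Reagents that add atoms: none
Why: Oxidative benzylic C–H etherification with DDQ: hydride abstraction should occur only at C4, the benzylic carbon ortho to the C5 methoxy (C1–H lies meta to it), and the C1 hydroxyl should capture the cation across ring B from its own face, so the bridge is cis by necessity, C4 becomes R without any selection and C1 is untouched.

Step 3
Reactants: 4 8-methoxynaphthalen-1-ol
Product: 5 4-bromo-8-methoxynaphthalen-1-ol
Conditions: NBS (1.0 equiv), MeCN, −20 → 0 °C, dark
Reagents that add atoms: N-bromosuccinimide, O=C1CCC(=O)N1Br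
Why: Electrophilic aromatic bromination; NBS in acetonitrile is para-selective for free 1-naphthols, and the free hydroxyl of ring C should outrank the methoxy group of ring D as director.

Step 4
Reactants: 5 4-bromo-8-methoxynaphthalen-1-ol
Product: 6 4-bromo-8-methoxynaphthalen-1-yl acetate
Conditions: Ac2O (1.5 equiv), pyridine (3 equiv), DMAP (5 mol %), CH2Cl2, 0 °C → rt
Reagents that add atoms: acetic anhydride, CC(=O)OC(C)=O
Why: O-acylation of the naphthol; the acetate removes the phenolic proton that could cleave a C–B bond, damps ring C against free Friedel–Crafts attack in step 6, and leaves in that step's work-up.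

Step 5
Reactants: 6 4-bromo-8-methoxynaphthalen-1-yl acetate
Product: 8 potassium [4-(acetyloxy)-5-methoxynaphthalen-1-yl]trifluoroborate, via pinacol boronate 7 (not isolated)
Conditions: B2pin2 (1.2 equiv), PdCl2(dppf) (3 mol %), KOAc (3 equiv), 1,4-dioxane, 85 °C; filter, concentrate; then aq KHF2 (4.5 M, 4 equiv), MeCN, 0 °C → rt; precipitate from acetone/Et2O
Reagents that add atoms: bis(pinacolato)diboron, CC1(C)OB(OC1(C)C)B1OC(C)(C)C(C)(C)O1; potassium hydrogen difluoride, [K+].[F-].F
Why: Miyaura borylation of the aryl bromide (acetate and methyl ether are inert to PdCl2(dppf)/KOAc) followed by fluoride exchange of the crude pinacol ester should give a crystalline aryl donor whose boron becomes a Lewis acid only in step 6.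

Step 6
Reactants: 3 (1S,4R)-5-methoxy-1,2,3,4-tetrahydro-1,4-epoxynaphthalene; 8 potassium [4-(acetyloxy)-5-methoxynaphthalen-1-yl]trifluoroborate
Product: 12 (1S,4S)-4-(4-hydroxy-5-methoxynaphthalen-1-yl)-5-methoxy-1,2,3,4-tetrahydronaphthalen-1-ol, via aryldifluoroborane 9 (not isolated), via borate zwitterion 10 (not isolated), via difluoroboryl ether 11 (not isolated)
Conditions: 8 (1.2 equiv), TMSCl (1.15 equiv), MeCN, rt; evaporate, take up in CH2Cl2; 3 (1.0 equiv), CH2Cl2 (0.05 M), −78 → −20 °C; then K2CO3 (6 equiv), MeOH/H2O (degassed), 0 °C → rt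
Reagents that add atoms: none
Why: Proposed new method: fluoride abstraction from 8 by TMSCl should give borane 9 as the only Lewis acid present; it binds the bridging oxygen of 3, the O–C4 bond ionises (C4 is ortho-methoxybenzylic, C1 is not) to give zwitterion 10, in which the C4 cation lies under an aryl(alkoxy)difluoroborate still bound to the C1 oxygen, and the aryl group then shifts from tetracoordinate boron to C4 across ring B through a seven-membered, boat-like transition state (C4···C1′–B–O–C1–C2–C3) to leave difluoroboryl ether 11. The closest known reaction types are the Petasis borono-Mannich reaction and hydroxyl-directed boronate additions to cyclic N-acyliminium and oxocarbenium ions (aryl shift from a hydroxyl-bound borate to a neighbouring cation, there 1,2 and here 1,4 across a ring), substitutions of benzylic alcohols and acetals by organotrifluoroborates under fluoride abstraction, and retentive openings of epoxides by arylalanes. No ring is closed: the step opens the oxygen bridge and forms the C4–C1′ bond between ring B and ring C. The new C4 stereocentre is controlled by C1 through the O–B tether, because the aryl group can only arrive on the face the oxygen has left, so C4 reacts with retention (its descriptor changes from R to S only because the priorities change) and the cis-(1S,4S) product follows from geometry, not from a selection. The step needs ionisation at C4 and not C1 (secured by the ortho versus meta position of the C5 methoxy), bonding through C1′ (fixed by the boron, since the neutral borane is no nucleophile and only the borate formed at the C1 oxygen is, while the acetate keeps ring C from free Friedel–Crafts attack), and an aryl shift faster than loss of H3 (low temperature, no base, no free Brønsted acid). Carbonate in methanol then cleaves the O–BF2 group of 11 and the aryl acetate in the same flask.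

**Compound list**

1 | 5-methoxy-3,4-dihydronaphthalen-1(2H)-one | COc1cccc2c1CCCC2=O | starting material
2 | (S)-5-methoxy-1,2,3,4-tetrahydronaphthalen-1-ol | COc1cccc2c1CCC[C@@H]2O | intermediate
3 | (1S,4R)-5-methoxy-1,2,3,4-tetrahydro-1,4-epoxynaphthalene | COc1cccc2c1[C@H]3CC[C@@H]2O3 | intermediate
4 | 8-methoxynaphthalen-1-ol | COc1cccc2cccc(O)c12 | starting material
5 | 4-bromo-8-methoxynaphthalen-1-ol | COc1cccc2c(Br)ccc(O)c12 | intermediate
6 | 4-bromo-8-methoxynaphthalen-1-yl acetate | COc1cccc2c(Br)ccc(OC(C)=O)c12 | intermediate
7 | 8-methoxy-4-(4,4,5,5-tetramethyl-1,3,2-dioxaborolan-2-yl)naphthalen-1-yl acetate (pinacol boronate, not isolated) | COc1cccc2c(B3OC(C)(C)C(C)(C)O3)ccc(OC(C)=O)c12 | intermediate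
8 | potassium [4-(acetyloxy)-5-methoxynaphthalen-1-yl]trifluoroborate | [K+].COc1cccc2c([B-](F)(F)F)ccc(OC(C)=O)c12 | intermediate
9 | 4-(difluoroboranyl)-8-methoxynaphthalen-1-yl acetate (aryldifluoroborane, not isolated) | COc1cccc2c(B(F)F)ccc(OC(C)=O)c12 | intermediate
10 | zwitterion of the C4 benzylic cation and the C1-O-bound aryl(difluoro)borate, (1S) (not isolated) | COc1cccc2c1[CH+]CC[C@@H]2O[B-](F)(F)c1ccc(OC(C)=O)c2c(OC)cccc12 | intermediate
11 | 4-{(1S,4S)-4-[(difluoroboranyl)oxy]-8-methoxy-1,2,3,4-tetrahydronaphthalen-1-yl}-8-methoxynaphthalen-1-yl acetate (not isolated) | COc1cccc2c1[C@H](c1ccc(OC(C)=O)c3c(OC)cccc13)CC[C@@H]2OB(F)F | intermediate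
12 | (1S,4S)-4-(4-hydroxy-5-methoxynaphthalen-1-yl)-5-methoxy-1,2,3,4-tetrahydronaphthalen-1-ol (cis) | COc1cccc2c1[C@H](c1ccc(O)c3c(OC)cccc13)CC[C@@H]2O | target

**Count and risks**

Total steps: 6. Longest linear sequence: 4 (steps 3, 4, 5, 6).

Steps most likely to fail:

1. Step 6 (Proposed new method). After ionisation, loss of the C3 proton from the C4 cation (followed by protonolysis of the borate C–B bond by the acid released) may outrun the aryl shift across ring B. Alternatively, aryl transfer may occur between two molecules and then without facial control. The fallback uses known chemistry: the aryl group goes onto C4 at the ketone level and the C4 hydrogen comes last. It sets out from 2 and 5 and comes back at 12. Alcohol 2 would be silylated (TBSCl, imidazole, DMF) to tert-butyl{[(1S)-5-methoxy-1,2,3,4-tetrahydronaphthalen-1-yl]oxy}dimethylsilane F1. Its only benzylic methylene would be oxidised (CrO3, 3,5-dimethylpyrazole, CH2Cl2, −20 °C) to (4S)-4-[(tert-butyldimethylsilyl)oxy]-8-methoxy-3,4-dihydronaphthalen-1(2H)-one F2. Naphthol 5 would be silylated (TBSOTf, 2,6-lutidine) to [(4-bromo-8-methoxynaphthalen-1-yl)oxy](tert-butyl)dimethylsilane F3, and bromine–lithium exchange (n-BuLi, THF, −78 °C) would give {4-[(tert-butyldimethylsilyl)oxy]-5-methoxynaphthalen-1-yl}lithium F4. Addition of this aryllithium to the ketone would give the tertiary carbinol (4S)-4-[(tert-butyldimethylsilyl)oxy]-1-{4-[(tert-butyldimethylsilyl)oxy]-5-methoxynaphthalen-1-yl}-8-methoxy-1,2,3,4-tetrahydronaphthalen-1-ol F5, of which both C1 epimers serve. Ionic hydrogenation (Et3SiH, CF3CO2H, CH2Cl2, −78 → −40 °C) would ionise it to the diaryl cation and should deliver hydride along the axial path anti to the pseudoaxial C–OTBS group, leaving aryl and oxygen cis, to give tert-butyl{[(1S,4S)-4-{4-[(tert-butyldimethylsilyl)oxy]-5-methoxynaphthalen-1-yl}-5-methoxy-1,2,3,4-tetrahydronaphthalen-1-yl]oxy}dimethylsilane F6. TBAF in THF would then free both hydroxyls to give 12.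

2. Step 2. After hydride abstraction, loss of a C3 proton and further dehydrogenation or dehydration to a naphthalene may outrun capture of the cation by the hydroxyl across ring B, or the acidic hydroquinone may re-open the bridge. The fallback reaches the C4 cation by stepwise oxidation, reduction and acid ionisation. It sets out from 2 and comes back at 3. Acetylation (Ac2O, pyridine) would give (1S)-5-methoxy-1,2,3,4-tetrahydronaphthalen-1-yl acetate F7. Oxidation of its only benzylic methylene (CrO3, AcOH/H2O) would give (1S)-5-methoxy-4-oxo-1,2,3,4-tetrahydronaphthalen-1-yl acetate F8. NaBH4 in MeOH followed by K2CO3 would give (1S)-5-methoxy-1,2,3,4-tetrahydronaphthalene-1,4-diol F9 as a mixture of C4 epimers. Acid-catalysed cyclodehydration (pyridinium p-toluenesulfonate, CH2Cl2, 4 Å MS) should converge both epimers on 3 through the same ortho-methoxybenzylic cation.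

3. Step 5. Protonolysis of the electron-rich α-naphthyl C–B bond or loss of the acetate may occur during the fluoride exchange. The fallback makes the C–B bond through an aryllithium on the free naphthol and acetylates last. It sets out from 5 and comes back at 8. Deprotonation and bromine–lithium exchange (n-BuLi, 1 equiv, then t-BuLi, 2 equiv, THF, −78 °C) would give lithium 4-lithio-8-methoxynaphthalen-1-olate F10. Trapping with B(OiPr)3 and treatment with aq KHF2 would give potassium trifluoro(4-hydroxy-5-methoxynaphthalen-1-yl)borate F11. Acetylation of this salt (Ac2O, pyridine, MeCN) would give 8.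

**Further compounds**

F1 | step 6 | tert-butyl{[(1S)-5-methoxy-1,2,3,4-tetrahydronaphthalen-1-yl]oxy}dimethylsilane | COc1cccc2c1CCC[C@@H]2O[Si](C)(C)C(C)(C)C
F2 | step 6 | (4S)-4-[(tert-butyldimethylsilyl)oxy]-8-methoxy-3,4-dihydronaphthalen-1(2H)-one | COc1cccc2c1C(=O)CC[C@@H]2O[Si](C)(C)C(C)(C)C
F3 | step 6 | [(4-bromo-8-methoxynaphthalen-1-yl)oxy](tert-butyl)dimethylsilane | COc1cccc2c(Br)ccc(O[Si](C)(C)C(C)(C)C)c12
F4 | step 6 | {4-[(tert-butyldimethylsilyl)oxy]-5-methoxynaphthalen-1-yl}lithium | COc1cccc2c([Li])ccc(O[Si](C)(C)C(C)(C)C)c12
F5 | step 6 | (4S)-4-[(tert-butyldimethylsilyl)oxy]-1-{4-[(tert-butyldimethylsilyl)oxy]-5-methoxynaphthalen-1-yl}-8-methoxy-1,2,3,4-tetrahydronaphthalen-1-ol (both C1 epimers) | COc1cccc2c1C(O)(c1ccc(O[Si](C)(C)C(C)(C)C)c3c(OC)cccc13)CC[C@@H]2O[Si](C)(C)C(C)(C)C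
F6 | step 6 | tert-butyl{[(1S,4S)-4-{4-[(tert-butyldimethylsilyl)oxy]-5-methoxynaphthalen-1-yl}-5-methoxy-1,2,3,4-tetrahydronaphthalen-1-yl]oxy}dimethylsilane | COc1cccc2c1[C@H](c1ccc(O[Si](C)(C)C(C)(C)C)c3c(OC)cccc13)CC[C@@H]2O[Si](C)(C)C(C)(C)C
F7 | step 2 | (1S)-5-methoxy-1,2,3,4-tetrahydronaphthalen-1-yl acetate | COc1cccc2c1CCC[C@@H]2OC(C)=O
F8 | step 2 | (1S)-5-methoxy-4-oxo-1,2,3,4-tetrahydronaphthalen-1-yl acetate | COc1cccc2c1C(=O)CC[C@@H]2OC(C)=O
F9 | step 2 | (1S)-5-methoxy-1,2,3,4-tetrahydronaphthalene-1,4-diol (both C4 epimers) | COc1cccc2c1C(O)CC[C@@H]2O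
F10 | step 5 | lithium 4-lithio-8-methoxynaphthalen-1-olate | COc1cccc2c([Li])ccc(O[Li])c12
F11 | step 5 | potassium trifluoro(4-hydroxy-5-methoxynaphthalen-1-yl)borate | [K+].COc1cccc2c([B-](F)(F)F)ccc(O)c12
A1 | direct plan | 1-(2-bromo-3-methoxyphenyl)cyclopropan-1-ol | COc1cccc(C2(O)CC2)c1Br
A2 | direct plan | 4-[(tert-butyldimethylsilyl)oxy]-5-methoxy-1-naphthaldehyde | COc1cccc2c(C=O)ccc(O[Si](C)(C)C(C)(C)C)c12
A3 | direct plan | racemic 4-{hydroxy[2-(1-hydroxycyclopropyl)-6-methoxyphenyl]methyl}-8-methoxynaphthalen-1-ol | COc1cccc(C2(O)CC2)c1C(O)c1ccc(O)c2c(OC)cccc12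
A4 | direct plan | (S)-4-(4-hydroxy-5-methoxynaphthalen-1-yl)-5-methoxy-3,4-dihydronaphthalen-1(2H)-one | COc1cccc2c1[C@H](c1ccc(O)c3c(OC)cccc13)CCC2=O
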